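The suspected route in our stirred flask runs from starting material and coupling partner to intermediate A; second reagent takes that to intermediate B, and third reagent finishes it as target. Starting material may also take second reagent away as side product.

| flask | starting material | coupling partner | second reagent | third reagent | protic impurity | temperature | remark | time |
|---|---|---|---|---|---|---|---|---|
| ochre | 0.20 M | 2.5 equiv | 0.50 equiv | 1.1 equiv | 0.040 M | −10 °C | run made earlier |  |
| violet | 0.20 M | 2.5 equiv | 0.34 equiv | 1.1 equiv | 0.040 M | 5 °C | run made earlier |  |
| green | 0.20 M | 2.5 equiv | 0.75 equiv | 1.1 equiv | 0.040 M | −10 °C | run made earlier |  |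
| red | 0.20 M | 5 equiv | 0.50 equiv | 1.1 equiv | 0.040 M | 5 °C | run made earlier |  |
| Friday's | 0.20 M (fed, over 20 min) | 2.50 equiv | 0.500 equiv | 1.10 equiv | 0.0400 M | 5 °C | all else is in the flask from the start; the feed brings no volume worth counting | 30 min |
| Saturday's | 0.20 M | 2.50 equiv (fed, over 20 min) | 0.500 equiv | 1.10 equiv | 0.0400 M |  | the addition at −15 °C, then warmed to 5 °C; the feed brings no volume worth counting | 30 min |
| Sunday's | 0.20 M | 2.50 equiv (fed, over 20 min) | 0.500 equiv | 1.10 equiv | 0.0400 M | 5 °C | all else is in the flask from the start; the feed brings no volume worth counting | 30 min |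
| Tuesday's | 0.20 M | 2.50 equiv | 0.500 equiv | 1.10 equiv | 0.0400 M |  | everything together at the start at −15 °C, warmed to 5 °C at 20 min | 30 min |

| run | time / min | target / % |
|---|---|---|
| ochre | 3.00 | 1.1 |
| ochre | 10.0 | 2.4 |
| ochre | 15.0 | 5.2 |
| ochre | 25.0 | 4.4 |
| ochre | 40.0 | 10.0 |
| ochre | 50.0 | 11.5 |
| ochre | 60.0 | 14.3 |
| violet | 4.00 | 3.3 |
| violet | 8.00 | 6.3 |
| violet | 12.0 | 8.2 |
| violet | 15.0 | 10.6 |
| violet | 20.0 | 12.3 |
| violet | 25.0 | 13.6 |
| violet | 30.0 | 15.1 |
| green | 3.00 | 0 |
| green | 10.0 | 2.3 |
| green | 15.0 | 4.5 |
| green | 25.0 | 9.3 |
| green | 40.0 | 14.5 |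
| green | 50.0 | 18.6 |
| green | 60.0 | 20.7 |
| red | 6.00 | 10.8 |
| red | 12.0 | 17.3 |
| red | 20.0 | 24.1 |
| red | 25.0 | 27.8 |
| red | 30.0 | 28.5 |

(scatter of a reading: 1 percentage point)

- on the list of suspects stand: starting material + coupling partner -> intermediate A; second reagent + intermediate A -> intermediate B; third reagent + intermediate B -> target; starting material + second reagent -> side product; coupling partner + protic impurity -> quenched reagent; second reagent + target -> over-reaction product; starting material -> decomposition product

- the best flask by amount of target, in percent of the starting material charged; "all alike" if 1.5 percentage points covers them all (Friday's / Saturday's / Sunday's / Tuesday's / all alike)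
- amount of target at the end, in percent of the starting material charged, Friday's
- amount of target at the end, in percent of the starting material charged, Saturday's
- amount of target at the end, in percent of the starting material charged, Sunday's
- amount of target at the end, in percent of the starting material charged, Tuesday's

Each target uses one second reagent, so the charge allows 50.0% of the starting material. We call this the ceiling, and each side product takes one off it.

How fast do we climb towards it? We read the rate from the violet run and scale it to our charge, since green over ochre gives 1.45 at the end for 1.50 times the second reagent. The slowing is violet's mean rate up to 30.0 min over its early rate. For a flask fed over 20 min, we count the run from the middle of the feed.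

Early rate in violet, read at 8.00 min: 0.00788 min⁻¹ of the charge

Scaled to our second reagent: 0.0116 min⁻¹

Factor for the slowing, as read: 0.639

Factor for the feed: 0.667

Batch at 30 min: 22.2%

Friday's and Sunday's at 30 min: 14.8%

Our reckoning puts both fed flasks below the ceiling, so in 30 min we expect the rate to hold them down, and it does not separate them.

The forecast does separate them, giving 16% for Friday's and 14% for Sunday's, with 11% for Saturday's and 14% for Tuesday's. Its best flask is Friday's, and its ground for Sunday's is that “starting material eats second reagent while coupling partner is low”.

The simulation gives 24.9% for Friday's, 6.43% for Saturday's, 3.56% for Sunday's and 14.1% for Tuesday's, so the best flask is Friday's.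

    starting material + coupling partner → intermediate A (k = 1.46 M⁻¹ min⁻¹, Ea = 58.0 kJ mol⁻¹)
    second reagent + intermediate A → intermediate B (k = 6.70 M⁻¹ min⁻¹, Ea = 39.0 kJ mol⁻¹)
    third reagent + intermediate B → target (k = 0.377 M⁻¹ min⁻¹, Ea = 65.0 kJ mol⁻¹)
    starting material + second reagent → side product (k = 4.34 M⁻¹ min⁻¹, Ea = 51.0 kJ mol⁻¹)
    coupling partner + protic impurity → quenched reagent (k = 0.318 M⁻¹ min⁻¹, Ea = 65.0 kJ mol⁻¹)
    second reagent + target → over-reaction product (k = 0.112 M⁻¹ min⁻¹, Ea = 65.0 kJ mol⁻¹)
    starting material → decomposition product (k = 1.05 × 10⁻⁴ min⁻¹, Ea = 87.0 kJ mol⁻¹)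
    (constants at 5 °C)

Friday's flask is not at rest at 30.0 min: it holds 24.9% of target and 7.85% as intermediate B, with second reagent at 0%. Ten times the time takes its target to 32.8%, while side product stays at 16.8%. The ceiling less side product and twice the over-reaction product, which carries two second reagents, gives 32.8%. Sunday's flask holds 45.9% of side product at 30.0 min, so its ceiling less side product is 4.10%, and the same wait moves its target from 3.56% to 4.08%.

The runs are calculated with made-up constants, noise included.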